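**Remark on locants and faces:** C1 is the ring carbon bearing C7 (the CH2O carbon), C2–C5 are the oxygen-bearing ring carbons in order, and C6 is the vinylic CH. With C1→C6 drawn clockwise, "up" is toward the viewer. The target then has O3 and O4 up and O2 and O5 down, i.e. (2S,3S,4S,5R) in these locants, or (3R,4S,5S,6S) in cyclohexene numbering.

**Assumption:** no enantioselective form of the arene–triazolinedione cycloaddition/osmylation is relied on. The key step is run as the racemic process and the antipodes are separated directly afterwards.

## Structural features

The target has a single carbocycle, a cyclohex-1-ene (C1–C6), with one exocyclic carbon C7 on C1 and no other ring. Four contiguous stereocentres C2–C5 each carry an oxygen: O2/O3 are trans, O3/O4 cis and O4/O5 trans, so the two allylic oxygens O2 and O5 are cis to each other across the C6=C1 alkene. The five oxygens fall into three classes: benzoates on O7 and O2, an acetate on O3, and free hydroxyls on O4 and O5. The fragile elements are the three esters on a polyol (the O3 acetate can shift to the cis-vicinal O4 under base), the allylic benzoate at C2 and the allylic alcohol at C5. The cyclohexadienes on the way can aromatise or dimerise. The ring itself is not the difficulty; the difficulty is the absolute configuration and the sorting of the oxygens, above all O3 against O4 and O2 against O5. The key step exploits the fact that C1–C7 with the O7 benzoate is an intact benzyl benzoate. The cis O3/O4 pair lies meta and para to C7, which is where osmylation attacks the 2,5-cycloadduct of that arene with a triazolinedione. The temporary C2–N and C5–N bonds mark the two carbons that later receive the cis-1,4 oxygen pair.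

## Logic of the disconnections

**19 ⇒ 16 + 17.** The O3–C(acyl) bond is cut last, so that no later operation can move the acetate. This leaves 16, a triol carrying only benzoates. The forward step must put acetyl on O3 alone in the presence of O4 and O5. It does so through the cyclic orthoester 18 across the cis pair, opened under acid to the axial ester.

**16 ⇒ 15.** The O3/O4 ketal C–O bonds and the O5–Si bond are restored. Both masks fall in one acid treatment, so two protecting groups cost one step. The demand is that the benzoates and the allylic positions tolerate aqueous acid.

**15 ⇒ 14 + 10.** The O2–C(benzoyl) bond is cut. O2 is the only free hydroxyl of 14, so the acylation is unambiguous; it only has to overcome the hindrance beside C1.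

**14 ⇒ 13.** The O5–Si bond is cut. The two allylic hydroxyls of 13 differ only in their surroundings: O2 sits beside the substituted C1, O5 beside C6–H. The forward step must be a kinetically site-selective monosilylation.

**13 ⇒ 11 (through 12).** The C2–O and C5–O bonds are cut together. A cis-1,4-dioxygen pattern across an alkene is the retron of a diene photooxygenation followed by O–O reduction. Two stereocentres disappear and a ketal-protected diene remains. The addition must occur on the face opposite the ketal.

**11 ⇒ 9 + 10.** The O7–C(benzoyl) bond is cut, because the base that removes the urazole in the preceding step also saponifies this ester. The step is simple, but the diene must see only basic conditions.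

**9 ⇒ 6 (through 8 and 7).** In the retrosynthetic sense an N–N bridge is put back across C2 and C5 of the diene C2=C1–C6=C5. The diene termini are exactly the bridgeheads of an arenophile adduct. The forward step needs urazole hydrolysis, oxidation of the hydrazine and retro-[4+2] loss of N2, under which the C3/C4 mask must hold.

**6 ⇒ 5.** The two ketal C–O bonds are cut. The ketal protects the cis-diol through base and oxidation and later shields the upper face of the diene.

**5 ⇒ 4.** No bond is cut; the mirror-image forms are separated. This is placed directly after the key step so that nothing further is carried as racemate, and 4 offers hydroxyl, urazole and benzoate contacts for a chiral phase.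
- A ligand-controlled osmylation of racemic 3 is not relied on. Amine ligands and aqueous reoxidants do not coexist with the photoexcited triazolinedione, so recycling of the unwanted antipode through cycloreversion is not credible and the ceiling would stay that of a resolution.
- An enzymatic acylation is also set aside. Each antipode of 4 presents one hydroxyl of the configuration a lipase prefers, so both would be expected to react, and cis-vicinal monoacetates equilibrate by acyl shift.

**4 ⇒ 1 + 2 (through 3).** The C3–O and C4–O bonds (osmylation) and the C2–N and C5–N bonds (cycloaddition) are cut. This returns the whole skeleton to a bulk arene. The forward step must choose the benzyl ring over the benzoyl ring, the 2,5-mode over the 1,4-mode, the C3=C4 alkene over C1=C6, and the face remote from the urazole.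

## Other disconnections considered

**Alternative 1:** The cut is the ring bond C1–C2. It unfolds the carbocycle to the acyclic aldehyde–enoate A2, which maps onto the pentose A1. Sugar C2, C3 and C4 become ring C5, C4 and C3; the sugar aldehyde carbon becomes C6 after olefination; and the primary carbinol carbon becomes the C2 aldehyde. In the forward step a small nucleophilic trialkylphosphine adds to C6 of A2, the ester enolate attacks the C2 aldehyde, and expulsion of the phosphine restores the C1=C6 alkene to give A3.
- In its favour: C3, C4 and C5 come enantiopure from the chiral pool, so no separation of antipodes is needed. On absolute stereocontrol this plan is the better one.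
- In its favour: O2 emerges as the only free hydroxyl, so the O2/O5 problem of step 7 never arises. This is again better.
- In its favour: hydride reduction of the ester and double benzoylation of O2 and O7 would lead to 15, after which the end game is identical. On that part the two plans are equal.
- Against it here: the one stereocentre the closure creates, C2, must come out trans to O3 through facial selectivity of an aldol step. The aldehyde is epimerisable and the closure is reversible and often sluggish. The chosen plan fixes every relative configuration through a rigid bicycle and a ketal-shielded diene.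
- Against it here: reaching A2 from A1 needs olefination, ketalisation, differential protection of two hydroxyls and an oxidation, with oxa-Michael cyclisation onto the enoate as a hazard. C7 also arrives at the ester level and must be reduced.
- Step economy: roughly seven operations to A2, the closure, then four more. This is expected to be somewhat longer than the ten steps chosen, but all material has the right handedness.

**Alternative 2:** The cuts are C2–C3 and C4–C5. They divide the ring into the pyrone A4 (ring C5, C6, C1, C2 and C7) and the dioxole A5 (C3 and C4 with their oxygens already ketalised). In the forward step an inverse-electron-demand [4+2] cycloaddition of electron-poor A4 with electron-rich A5 gives a bridged lactone. A retro-[4+2] step then expels the bridge and leaves the diene ester A6.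
- In its favour: two ring bonds and the cis O3/O4 relationship are made in one thermal operation. The dienophile is symmetric, so there is no regiochemical question, and endo/exo selectivity is erased with the bridge. No osmium and no cryogenic photochemistry are needed.
- In its favour: hydride reduction of A6 would give 9, so the diene stage is reached in two steps instead of four. On step economy up to 9 this alternative is the better one.
- Against it here: both partners are achiral and nothing in a thermal cycloaddition selects a handedness. A6 would form as a racemate, and its structure is corrected to that in the list below. On absolute control the alternative is therefore only equal to the chosen plan.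
- Against it here: A6 and 9 lack the diol, urazole and benzoate contacts of 4 and are less robust objects to resolve.
- Against it here: A5 is volatile and not a stock reagent. The temperature needed for bridge loss invites aromatisation of A6 and a second cycloaddition of A6 with A5.
- Comparison: both plans are pericyclic and substrate-controlled in relative configuration, and both reach the same ketal-protected diene, so everything after 9 would be shared.

**Alternative 3:** The cuts are the C4–O and C5–O bonds of an oxirane. They lead back to the cyclohexadienyl trans-diol derivative A7 (O2 and O7 benzoylated, O3–H free, double bonds C4=C5 and C6=C1). In the forward step a peracid hydrogen-bonded to the allylic O3–H delivers oxygen to C4=C5 on the O3 face and gives the syn epoxy alcohol A8. Acetylation of the single free hydroxyl and hydrolytic anti opening at the allylic C5 would then complete 19.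
- In its favour: it follows the presumed biogenesis and needs only two further steps without any protecting group. On step economy after the key step it is clearly better.
- In its favour: the acetate goes onto the only hydroxyl present, so the O3/O4 question of step 10 does not exist. This is also better.
- Against it here: all the difficulty moves into A7, an enantiopure arene trans-dihydrodiol with differentiated oxygens, for which no short and reliable preparation is at hand. The chosen plan starts from a bulk arene.
- Against it here: A7 aromatises easily by 1,2-elimination of its allylic benzoate. The epoxidation must choose C4=C5 over the trisubstituted C6=C1 and gives an acid-sensitive vinyl oxirane beside a carboxylic acid by-product.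
- Against it here: the last opening must be cleanly SN2 at C5, since an ionising pathway would erode the trans O4/O5 relationship.
- Comparison: the alternative relies on hydrogen-bond direction and allylic activation, the chosen plan on steric shielding by a bridge and a ketal. The former is more elegant and the latter more predictable. Whether the alternative is shorter overall depends on the unknown length of the route to A7.

Key step: step 1

## Route

**Step 1**
Reactants: 1 benzyl benzoate; 2 4-methyl-1,2,4-triazoline-3,5-dione (MTAD)
Product: 4 racemic urazole-bridged cis-3,4-diol, via racemic para-cycloadduct 3 (not isolated)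
Conditions: 1 (2 equiv), 2, CH2Cl2, white LEDs, −78 °C; then OsO4 (5 mol %), NMO, acetone/H2O, −78 → 0 °C, dark; Na2SO3 work-up
Reagents that add atoms: 4-methyl-1,2,4-triazoline-3,5-dione CN1C(=O)N=NC1=O; osmium tetroxide O=[Os](=O)(=O)=O; N-methylmorpholine N-oxide C[N+]1([O-])CCOCC1
Why: Visible light excites 2, which forms an exciplex with the more electron-rich benzyl ring of 1 (the benzoyl ring is deactivated by its carbonyl) and closes the C2–N and C5–N bonds in a formal [4+2] para-cycloaddition (4π of the arene, 2π of N=N); this closes the six-membered C4N2 ring of a 2,3-diazabicyclo[2.2.2]octa-5,7-diene. The 2,5-mode is preferred over the 1,4-mode because the latter would place the side chain on a congested bridgehead, so C7 stays on the trisubstituted C1=C6 alkene. The closest known reaction type is the visible-light triazolinedione para-cycloaddition to monosubstituted benzenes with Upjohn dihydroxylation (OsO4/NMO) of the cold cycloadduct. C2 and C5 are created together as bridgeheads: the suprafacial bridge fixes their relative configuration, and since neither arene face is preferred, 3 forms as a racemate. OsO4 then adds by suprafacial [3+2] cycloaddition to C3=C4, the only disubstituted and unhindered alkene (C1=C6 is trisubstituted and carries the electron-withdrawing allylic benzoate), from the face remote from the urazole, whose N–N bridge and carbonyl groups block the other face; this sets C3 and C4 cis to each other and anti to the nitrogen bridge. The osmylation must outrun thermal retro-cycloaddition of 3, which is why the oxidant is added at −78 °C and the mixture is warmed slowly. Site, regio- and relative stereochemistry thus come from the substrate alone, while the absolute sense is settled in step 2.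

**Step 2**
Reactants: 4 racemic urazole-bridged cis-3,4-diol
Product: 5 enantiopure urazole-bridged cis-3,4-diol (O3/O4 up; N–N bridge down)
Conditions: preparative SFC, amylose tris(3,5-dimethylphenylcarbamate) on silica, CO2/MeOH, 35 °C
Reagents that add atoms: none
Why: Resolution of enantiomers by chromatography on a polysaccharide carbamate chiral stationary phase; the diol, the urazole carbonyls and the benzoate of 4 supply the hydrogen-bond and π contacts on which such phases discriminate. No stereocentre is touched, and the wanted antipode should be identified by anomalous-dispersion X-ray analysis of 5 or by correlation with the optical rotation of 19.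

**Step 3**
Reactants: 5 enantiopure urazole-bridged cis-3,4-diol
Product: 6 urazole-bridged 3,4-O-isopropylidene ketal
Conditions: Me2C(OMe)2, p-TsOH·H2O (cat.), acetone, rt
Reagents that add atoms: 2,2-dimethoxypropane COC(C)(C)OC
Why: Acid-catalysed transketalisation (acetonide formation) of the cis-diol; no stereocentre changes, and the ketal is stable to the base and oxidant of step 4.

**Step 4**
Reactants: 6 urazole-bridged 3,4-O-isopropylidene ketal
Product: 9 dienyl alcohol acetonide, via bicyclic hydrazine 7 (not isolated), via bicyclic diazene 8 (not isolated)
Conditions: KOH, i-PrOH, reflux; AcOH to pH 6; CuCl2 (aq), 0 °C; aq NH3, rt (−N2)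
Reagents that add atoms: none
Why: Base hydrolysis of the urazole with double decarboxylation gives the cyclic hydrazine 7 and saponifies the C7 benzoate; divalent copper oxidises 7 to the diazene 8 (held as its CuCl complex and released by ammonia), which loses N2 by retro-[4+2] cycloreversion at room temperature. C2 and C5 become sp2, and the ketal-protected C3/C4 centres are untouched.

**Step 5**
Reactants: 9 dienyl alcohol acetonide; 10 benzoyl chloride
Product: 11 dienyl benzoate acetonide
Conditions: BzCl, Et3N, DMAP (cat.), CH2Cl2, 0 °C
Reagents that add atoms: benzoyl chloride O=C(Cl)c1ccccc1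
Why: DMAP-catalysed acylation of the primary allylic alcohol; the medium stays basic so that the diene does not aromatise, and 11 is used promptly to limit Diels–Alder dimerisation.

**Step 6**
Reactants: 11 dienyl benzoate acetonide
Product: 13 cis-2,5-diol acetonide, via anti endoperoxide 12 (not isolated)
Conditions: O2, tetraphenylporphyrin (cat.), visible light, CH2Cl2, −30 °C; then thiourea, MeOH, rt
Reagents that add atoms: dioxygen O=O
Why: Sensitised photooxygenation: singlet oxygen adds in a [4+2] cycloaddition to the diene termini C2 and C5 on the face opposite the ketal, whose methyl group covers the upper face, so both new C–O bonds are cis to each other and trans to O3/O4. Thiourea then reduces the O–O bond without touching a C–O bond, the alkene or the ester.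

**Step 7**
Reactants: 13 cis-2,5-diol acetonide
Product: 14 O5 tert-butyldimethylsilyl ether with free O2–H
Conditions: TBSCl (1.05 equiv), imidazole, DMF, 0 °C
Reagents that add atoms: tert-butyldimethylsilyl chloride CC(C)(C)[Si](C)(C)Cl
Why: Kinetic site-selective silylation: O5 is flanked by the unsubstituted C6–H whereas O2 sits beside C1 with its CH2OBz arm, so the less hindered O5 should react first. Low temperature and a single equivalent of silyl chloride hold back bis-silylation and any 1,3-benzoyl shift from O7.

**Step 8**
Reactants: 14 O5 tert-butyldimethylsilyl ether with free O2–H; 10 benzoyl chloride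
Product: 15 fully protected 2,7-dibenzoate (3,4-ketal; O5 silyl ether)
Conditions: BzCl, pyridine, DMAP (cat.), CH2Cl2, 0 °C → rt
Reagents that add atoms: benzoyl chloride O=C(Cl)c1ccccc1
Why: DMAP-catalysed benzoylation of the only free hydroxyl; only the O–H bond reacts, so the configuration at C2 is retained.

**Step 9**
Reactants: 15 fully protected 2,7-dibenzoate
Product: 16 3,4,5-triol 2,7-dibenzoate
Conditions: TFA/H2O (9:1), 0 °C → rt
Reagents that add atoms: none
Why: Acid hydrolysis of the ketal and the silyl ether in one operation; benzoates are stable to aqueous acid at this temperature, and the electron-poor polyoxygenated ring resists allylic ionisation.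

**Step 10**
Reactants: 16 3,4,5-triol 2,7-dibenzoate; 17 trimethyl orthoacetate
Product: 19 target 3-O-acetate, via cyclic orthoacetate 18 (not isolated)
Conditions: MeC(OMe)3, CSA (cat.), MeCN, rt; then AcOH/H2O (4:1), rt
Reagents that add atoms: trimethyl orthoacetate COC(C)(OC)OC; water O
Why: Regioselective monoacylation of a cis-diol through its cyclic orthoester: only the cis O3/O4 pair closes a five-membered orthoester (O5 is trans to O4), and mild acid hydrolysis opens it to the axial ester. In the preferred half-chair the C2 benzoate is pseudoaxial to avoid allylic strain with the C1 side chain, which makes O3 axial and O4 equatorial, so the acetate should end on O3. The acidic medium suppresses acyl migration, and the opening has close analogy in pyranoside triols that carry a cis-diol beside a trans hydroxyl.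

## Compound list

1 | benzyl benzoate | O=C(OCc1ccccc1)c1ccccc1 | starting material
2 | 4-methyl-1,2,4-triazoline-3,5-dione (MTAD) | CN1C(=O)N=NC1=O | starting material
3 | racemic para-cycloadduct: 2,3-diazabicyclo[2.2.2]octa-5,7-diene with bridgeheads C2 and C5, N-methylurazole on the N–N bridge, CH2OBz on C1 of the C1=C6 alkene (both antipodes written) | C1=C[C@H]2C=C(COC(=O)c3ccccc3)[C@@H]1N1N2C(=O)N(C)C1=O.C1=C[C@@H]2C=C(COC(=O)c3ccccc3)[C@H]1N1N2C(=O)N(C)C1=O | intermediate (not isolated)
4 | racemic urazole-bridged cis-3,4-diol, diol anti to the N–N bridge, C1=C6 alkene, C7 benzoate (both antipodes written) | O[C@H]1[C@@H](O)[C@H]2C=C(COC(=O)c3ccccc3)[C@@H]1N1N2C(=O)N(C)C1=O.O[C@@H]1[C@H](O)[C@@H]2C=C(COC(=O)c3ccccc3)[C@H]1N1N2C(=O)N(C)C1=O | intermediate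
5 | enantiopure urazole-bridged cis-3,4-diol: O3 and O4 up, N–N bridge down at C2 and C5 | O[C@H]1[C@@H](O)[C@H]2C=C(COC(=O)c3ccccc3)[C@@H]1N1N2C(=O)N(C)C1=O | intermediate
6 | 3,4-O-isopropylidene ketal of 5 | CC1(C)O[C@H]2[C@@H](O1)[C@H]3C=C(COC(=O)c4ccccc4)[C@@H]2N2N3C(=O)N(C)C2=O | intermediate
7 | bicyclic hydrazine: 2,3-diazabicyclo[2.2.2]oct-5-ene (N–H, N–H) with the 3,4-ketal and free C7–OH | CC1(C)O[C@H]2[C@@H](O1)[C@H]3C=C(CO)[C@@H]2NN3 | intermediate (not isolated)
8 | bicyclic diazene: the N=N analogue of 7 | CC1(C)O[C@H]2[C@@H](O1)[C@H]3C=C(CO)[C@@H]2N=N3 | intermediate (not isolated)
9 | dienyl alcohol acetonide: diene C2=C1–C6=C5, C7–OH, cis-3,4-ketal up | CC1(C)O[C@H]2[C@@H](O1)C=CC(CO)=C2 | intermediate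
10 | benzoyl chloride | O=C(Cl)c1ccccc1 | starting material
11 | dienyl benzoate acetonide: 9 with O7 benzoylated | CC1(C)O[C@H]2[C@@H](O1)C=CC(COC(=O)c3ccccc3)=C2 | intermediate
12 | anti endoperoxide: O–O bridge down across C2 and C5, ketal up, C1=C6 alkene | CC1(C)O[C@H]2[C@@H](O1)[C@H]3C=C(COC(=O)c4ccccc4)[C@@H]2OO3 | intermediate (not isolated)
13 | cis-2,5-diol acetonide: O2–H and O5–H down, 3,4-ketal up, C7 benzoate | CC1(C)O[C@H]2[C@@H](O1)[C@H](O)C=C(COC(=O)c3ccccc3)[C@@H]2O | intermediate
14 | O5 tert-butyldimethylsilyl ether of 13 with free O2–H | CC1(C)O[C@H]2[C@@H](O1)[C@H](O[Si](C)(C)C(C)(C)C)C=C(COC(=O)c3ccccc3)[C@@H]2O | intermediate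
15 | 2,7-dibenzoate with 3,4-ketal and O5 silyl ether | CC1(C)O[C@H]2[C@@H](O1)[C@H](O[Si](C)(C)C(C)(C)C)C=C(COC(=O)c3ccccc3)[C@@H]2OC(=O)c1ccccc1 | intermediate
16 | 3,4,5-triol 2,7-dibenzoate: O3 and O4 up, O2 and O5 down | O[C@H]1[C@@H](O)[C@H](O)C=C(COC(=O)c2ccccc2)[C@@H]1OC(=O)c1ccccc1 | intermediate
17 | trimethyl orthoacetate | COC(C)(OC)OC | starting material
18 | cyclic 3,4-orthoacetate of 16 (both epimers at the orthoester carbon) | COC1(C)O[C@H]2[C@@H](O1)[C@H](O)C=C(COC(=O)c3ccccc3)[C@@H]2OC(=O)c1ccccc1 | intermediate (not isolated)
19 | target: [(3R,4S,5S,6S)-5-acetoxy-6-benzoyloxy-3,4-dihydroxycyclohex-1-en-1-yl]methyl benzoate | CC(=O)O[C@H]1[C@@H](O)[C@H](O)C=C(COC(=O)c2ccccc2)[C@@H]1OC(=O)c1ccccc1 | target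

## Step count and least certain steps

Total: 10 steps. Longest linear sequence: 10 steps (from 1 and 2 to 19).

**Step 1 (key step).** The most likely failure is loss of conversion, either through competition of the benzoyl ring of 1 for the excited arenophile or through thermal cycloreversion of 3 before the osmylation is complete; the two arene rings differ only electronically and 3 is stable only in the cold. Fallback (sets out from 2, returns at 9): the same disconnection is run on an arene with a single ring, benzyl acetate F1. Under the conditions of step 1 this should give the racemic cycloadduct F2 (not isolated) and the racemic diol acetate F3. F3 is resolved on the chiral phase to the diol acetate F4 and ketalised to the acetonide acetate F5. Under the conditions of step 4, F5 loses its acetate together with the urazole and rejoins the route at 9 through 7 and 8.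

**Step 2.** The most likely failure is insufficient discrimination of the antipodes or low loading capacity on the chiral phase, since the polar diol may dissolve poorly in the mobile phase. Fallback (sets out from 4, returns at 9): 4 is esterified with (S)-O-acetylmandelic acid (DCC, DMAP) to the diastereomeric bis-esters, the wanted bis-mandelate F6 and the bis-mandelate of the mirror-image diol F7, which are separated by crystallisation or ordinary silica chromatography. K2CO3 in methanol strips all esters from F6 to give the urazole triol F8. Ketalisation as in step 3 gives the acetonide alcohol F9, which under the conditions of step 4 rejoins the route at 9.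

**Step 7.** The most likely failure is loss of site discrimination between O5 and O2, or a base-induced 1,3-shift of benzoyl from O7 to O2, because the two allylic hydroxyls differ only in their steric surroundings. Fallback (sets out from 9, returns at 15):
- 9 is photooxygenated and reduced as in step 6 without prior benzoylation, through the endoperoxide alcohol F10 (not isolated) to the triol acetonide F11.
- 1,1′-Carbonyldiimidazole closes the six-membered cyclic carbonate F12 across the 1,3-related O7 and O2, the only pair that can be bridged, so O5 remains the sole free hydroxyl.
- Silylation gives the silyl ether carbonate F13, and K2CO3 in methanol removes the carbonate to give the 2,7-diol F14.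
- 10 (2 equiv) with pyridine/DMAP benzoylates O7 and O2 together to give 15.

**Step 10.** The most likely failure is capture of the free O5 hydroxyl by the orthoester reagent, or leakage of acetyl to O4 through opening of the other C–O bond, since three hydroxyls are free. Fallback (sets out from 15, returns at 19): O5 is kept blocked. Aqueous acetic acid at 40 °C removes only the ketal of 15 to give the diol silyl ether F15. 17 with CSA, followed by aqueous acetic acid, passes through the orthoacetate F16 (not isolated) to the monoacetate silyl ether F17. HF·pyridine in THF/pyridine, an acidic desilylation that does not promote acyl shift, then gives 19.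

## Further compounds

F1 | step 1 | benzyl acetate | CC(=O)OCc1ccccc1
F2 | step 1 | racemic para-cycloadduct of benzyl acetate with 2 (both antipodes written) | C1=C[C@H]2C=C(COC(C)=O)[C@@H]1N1N2C(=O)N(C)C1=O.C1=C[C@@H]2C=C(COC(C)=O)[C@H]1N1N2C(=O)N(C)C1=O
F3 | step 1 | racemic urazole-bridged cis-3,4-diol with C7 acetate (both antipodes written) | O[C@H]1[C@@H](O)[C@H]2C=C(COC(C)=O)[C@@H]1N1N2C(=O)N(C)C1=O.O[C@@H]1[C@H](O)[C@@H]2C=C(COC(C)=O)[C@H]1N1N2C(=O)N(C)C1=O
F4 | step 1 | enantiopure urazole-bridged cis-3,4-diol with C7 acetate (O3/O4 up) | O[C@H]1[C@@H](O)[C@H]2C=C(COC(C)=O)[C@@H]1N1N2C(=O)N(C)C1=O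
F5 | step 1 | 3,4-O-isopropylidene ketal of F4 | CC1(C)O[C@H]2[C@@H](O1)[C@H]3C=C(COC(C)=O)[C@@H]2N2N3C(=O)N(C)C2=O
F6 | step 2 | 3,4-bis[(S)-O-acetylmandelate] of 5 | CC(=O)O[C@@H](c1ccccc1)C(=O)O[C@H]1[C@@H](OC(=O)[C@@H](OC(C)=O)c2ccccc2)[C@H]2C=C(COC(=O)c3ccccc3)[C@@H]1N1N2C(=O)N(C)C1=O
F7 | step 2 | 3,4-bis[(S)-O-acetylmandelate] of the mirror-image diol | CC(=O)O[C@@H](c1ccccc1)C(=O)O[C@@H]1[C@H](OC(=O)[C@@H](OC(C)=O)c2ccccc2)[C@@H]2C=C(COC(=O)c3ccccc3)[C@H]1N1N2C(=O)N(C)C1=O
F8 | step 2 | urazole-bridged triol (3,4-diol; free C7–OH) | O[C@H]1[C@@H](O)[C@H]2C=C(CO)[C@@H]1N1N2C(=O)N(C)C1=O
F9 | step 2 | 3,4-O-isopropylidene ketal of F8 (free C7–OH) | CC1(C)O[C@H]2[C@@H](O1)[C@H]3C=C(CO)[C@@H]2N2N3C(=O)N(C)C2=O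
F10 | step 7 | anti endoperoxide of 9 (free C7–OH) | CC1(C)O[C@H]2[C@@H](O1)[C@H]3C=C(CO)[C@@H]2OO3
F11 | step 7 | 2,5,7-triol acetonide (O2, O5 down; ketal up) | CC1(C)O[C@H]2[C@@H](O1)[C@H](O)C=C(CO)[C@@H]2O
F12 | step 7 | O7,O2 cyclic carbonate of F11 (free O5–H) | CC1(C)O[C@H]2[C@@H](O1)[C@H](O)C=C3COC(=O)O[C@H]23
F13 | step 7 | O5 tert-butyldimethylsilyl ether of F12 | CC1(C)O[C@H]2[C@@H](O1)[C@H](O[Si](C)(C)C(C)(C)C)C=C3COC(=O)O[C@H]23
F14 | step 7 | 2,7-diol with 3,4-ketal and O5 silyl ether | CC1(C)O[C@H]2[C@@H](O1)[C@H](O[Si](C)(C)C(C)(C)C)C=C(CO)[C@@H]2O
F15 | step 10 | 3,4-diol 2,7-dibenzoate with O5 silyl ether | O[C@H]1[C@@H](O)[C@H](O[Si](C)(C)C(C)(C)C)C=C(COC(=O)c2ccccc2)[C@@H]1OC(=O)c1ccccc1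
F16 | step 10 | cyclic 3,4-orthoacetate of F15 (both epimers at the orthoester carbon) | COC1(C)O[C@H]2[C@@H](O1)[C@H](O[Si](C)(C)C(C)(C)C)C=C(COC(=O)c3ccccc3)[C@@H]2OC(=O)c1ccccc1
F17 | step 10 | 3-O-acetate 2,7-dibenzoate with free O4–H and O5 silyl ether | CC(=O)O[C@H]1[C@@H](O)[C@H](O[Si](C)(C)C(C)(C)C)C=C(COC(=O)c2ccccc2)[C@@H]1OC(=O)c1ccccc1
A1 | alternative 1 | D-arabinose (open-chain form) | O=C[C@@H](O)[C@H](O)[C@H](O)CO
A2 | alternative 1 | acyclic aldehyde–enoate: ethyl (E)-enoate C6=C1, O5 silyl ether, 3,4-ketal, C2 aldehyde | O=C[C@H]1OC(C)(C)O[C@H]1[C@H](O[Si](C)(C)C(C)(C)C)/C=C/C(=O)OCC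
A3 | alternative 1 | ethyl cyclohexenecarboxylate with free O2–H, 3,4-ketal and O5 silyl ether | CC1(C)O[C@H]2[C@@H](O1)[C@H](O[Si](C)(C)C(C)(C)C)C=C(C(=O)OCC)[C@@H]2O
A4 | alternative 2 | methyl coumalate | COC(=O)C1=COC(=O)C=C1
A5 | alternative 2 | 2,2-dimethyl-1,3-dioxole | CC1(C)OC=CO1
A6 | alternative 2 | methyl 3,4-isopropylidenedioxycyclohexa-1,5-diene-1-carboxylate, racemic as formed (both antipodes written) | CC1(C)O[C@H]2[C@@H](O1)C=CC(C(=O)OC)=C2.CC1(C)O[C@@H]2[C@H](O1)C=CC(C(=O)OC)=C2
A7 | alternative 3 | cyclohexa-dienyl trans-2,3-diol 2,7-dibenzoate with free O3–H | O[C@H]1C=CC=C(COC(=O)c2ccccc2)[C@@H]1OC(=O)c1ccccc1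
A8 | alternative 3 | syn 4,5-epoxy alcohol 2,7-dibenzoate | O[C@H]1[C@H]2O[C@H]2C=C(COC(=O)c2ccccc2)[C@@H]1OC(=O)c1ccccc1
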